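Prd is the one thing read in these flasks, so whatever we say about Cat must come from how fast c(Prd) grows.

| setting | winter | midnight | dawn | autumn | spring |
|---|---|---|---|---|---|
| Sub | 1.00 M | 0.600 M | 3.00 M | 1.00 M | 0.500 M |
| Cat | 0.0300 M | 0.0300 M | 0.0300 M | 0.0150 M | 0.00990 M |
| time |  |  |  |  | 22 min |

| run | time / min | [Prd] / M |
|---|---|---|
| winter run | 0.88 | 0.067 |
| winter run | 1.7 | 0.130 |
| winter run | 3.2 | 0.234 |
| winter run | 6.1 | 0.408 |
| winter run | 12 | 0.673 |
| winter run | 22 | 0.895 |
| midnight run | 0.88 | 0.047 |
| midnight run | 1.7 | 0.090 |
| midnight run | 3.2 | 0.158 |
| midnight run | 6.1 | 0.279 |
| midnight run | 12 | 0.424 |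
| midnight run | 22 | 0.549 |
| dawn run | 0.88 | 0.118 |
| dawn run | 1.7 | 0.225 |
| dawn run | 3.2 | 0.421 |
| dawn run | 6.1 | 0.782 |
| dawn run | 12 | 1.438 |
| dawn run | 22 | 2.270 |
| autumn run | 0.88 | 0.025 |
| autumn run | 1.7 | 0.055 |
| autumn run | 3.2 | 0.103 |
| autumn run | 6.1 | 0.185 |
| autumn run | 12 | 0.343 |
| autumn run | 22 | 0.558 |

(readings scatter by 0.003 M)

- Overall: Sub -> Prd, with Cat as catalyst.
- Constant volume, constant temperature.
- The analysis sees a species whether free or bound.
- An order is taken over about fifteen percent of the charge, up and down.

1. how the opening rate goes with [Cat] round the charge of the winter run: the exponent of the rate at two percent of Sub gone to Prd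
2. how the opening rate goes with [Sub] round the charge of the winter run: the exponent of the rate at two percent of Sub gone to Prd (one fixed amount of Prd, the same in the runs compared)
3. the midnight run starts with 0.400 M less of Sub than the winter run, and with no Prd. Compared where both hold the same amount of Sub, once fifteen percent of what the midnight run was charged with has turned into Prd, is the midnight run faster, slower or alike (within a tenth)?
4. Prd in the spring run at 22 min, as a share of the Sub charged

**Q: The autumn run has the same c(Sub) as the winter run, but less Cat. What do the readings say?**

A: I compare the times at which the two runs reach one c(Prd). The autumn run reads 0.185 M at 6.1 min, and a straight line between the winter readings puts that amount at 2.49 min in the winter run. In logarithms the time goes up by 0.389 and c(Cat) goes down by 0.301, so the exponent over that step is 1.29.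

**Q: Is that the order asked for?**

A: No, that step is too wide. The order asked for is local, round the winter charge.

**Q: Then what could give an exponent above one?**

A: The plainest picture is that a fixed amount is lost from each charge and the rest of the Cat works in proportion. From those two times the autumn rate stands at 0.409 of the winter rate, and setting that equal to (autumn Cat less the loss) over (winter Cat less the loss) gives 0.00463 M. I call this the toll, the amount of Cat a charge loses before it works. The local exponent is then c(Cat) over c(Cat) less the toll, which is 1.18 for the winter run.

**Q: Does Prd slow the flask?**

A: This is a same-excess test. The winter run passes 0.592 M of Sub at 6.1 min, near the midnight charge. Its mean rate over the next stretch, set against the midnight run's mean rate from its start, gives a ratio of 1.02. So I call them alike.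

**Q: What about the spring run?**

A: The midnight run holds the spring c(Sub) at 1.92 min. After the toll, spring Cat works at 0.208 of midnight Cat, so 22 min of the spring run counts as 4.57 min on the midnight clock. That brings us to 6.49 min, where a straight line between the readings gives 0.289 M of Prd. Less the Prd already on the curve at that starting point, this leaves 37.7% of the spring charge.

The forecast, made from these runs, gives 1.22 (1.1 to 1.37) for the Cat order and 0.64 (0.57 to 0.71) for the Sub order. It calls the midnight comparison alike and puts the spring run at 41% (36% to 46%). On the exponent above one it says: “This suggests an active dimer or a small poison”. My Cat order is lower than its figure, and so is my spring share.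

The flask gives 1.2 for the Cat order, 0.64 for the Sub order, alike for the midnight comparison and 38.1% for the spring run.

    Cat + Sub → Prd + Cat (5.094 /M/min)
    Cat + Sub ⇌ Cat.Sub, settled at all times (0.6260 /M)
    Cat + L → E

The toll as read from the runs is 15.4% of the Cat in the winter run but 46.8% in the spring run, a heavier share. The spring run shows what that costs: without the conversion of Cat + L into E, it reaches 60.0% of its Sub instead of 38.1%.

The numbers in the tables are calculated for an exercise; the scatter is artificial.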